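This flask is slow, and slowness invites the simplest bench rule: read how much electrophile goes per hour and multiply by the time.

the same everywhere: electrophile 20 mM

| charge | free base | protonated nucleophile | remark | time |
|---|---|---|---|---|
| beta | 29 mM | 36 mM | run made earlier |  |
| epsilon | 65 mM | 36 mM | run made earlier |  |
| ash | 45.0 mM | 36.0 mM |  | 3.0 h |
| maple | 30.0 mM | 36.0 mM |  | 3.0 h |
| larch | 20.0 mM | 36.0 mM |  | 3.0 h |

| run | time / min | electrophile / % | target / % |
|---|---|---|---|
| beta | 8.00 | 99.5 | 0.6 |
| beta | 12.0 | 100.0 | 0.6 |
| beta | 15.0 | 99.3 | 0.3 |
| beta | 25.0 | 99.3 | 1.4 |
| beta | 40.0 | 97.7 | 1.4 |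
| beta | 60.0 | 96.5 | 1.4 |
| beta | 90.0 | 94.9 | 2.0 |
| epsilon | 5.00 | 99.8 | 0.8 |
| epsilon | 15.0 | 99.3 | 1.0 |
| epsilon | 25.0 | 98.3 | 1.4 |
| epsilon | 40.0 | 96.8 | 1.1 |
| epsilon | 50.0 | 97.0 | 1.5 |
| epsilon | 80.0 | 95.0 | 1.8 |
| epsilon | 90.0 | 94.1 | 2.1 |

(readings scatter by 0.3 percentage points)

- percent here means electrophile units held: one side product counts as two
- the numbers in the tables scatter by 0.3 percentage points (one standard deviation)
- steps under discussion: electrophile + nucleophile -> acid set free + target; nucleophile + acid set free <-> protonated nucleophile; acid set free + free base <-> salt of the base; 2 free base -> self-condensation product; electrophile + target -> side product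

1. part of the electrophile that has reacted at the end, ash
2. part of the electrophile that has reacted at the end, maple
3. part of the electrophile that has reacted at the end, larch
4. what raising the concentration of free base from its lowest to its highest value here does to the part of the electrophile that has reacted (changes below 5 percentage points count as none) (it falls / it rises / no change)

By 90.0 min, beta has lost 5.10% of its electrophile and epsilon 5.90%. I average the two losses and divide by that time:

    s = mean loss / last reading time = 0.0367 h⁻¹

So s, the fraction of the charged electrophile lost per hour, is a mean rate from the start to the last reading, and it gives: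

    s · t = 11.0% at 3.0 h

Epsilon holds 2.24 times the free base of beta and has lost 0.8 percentage points more, a gap between two readings that each scatter by 0.3 points. From larch to ash the free base rises by nearly the same factor, 2.25, so I stretch that gap to the asked time:

    spread = gap · t / t_last = 1.6 points

This is less than the 5 points that counts as a change, so I expect no change.

The rule ends where the readings end, and the ratio t / t_last tells where that lies. Here the asked time is twice the last reading, so the rule is guessing beyond what was read.

The forecast gives 11% for ash, 10.3% for maple and 9% for larch, with no change as the trend. Its ground is this: “Free nucleophile seems to be set by the protonated nucleophile/base buffer”. My s gives one figure for the three flasks, whereas the forecast tilts them with the free base.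

    electrophile + nucleophile → acid set free + target (k = 0.0270 M⁻¹ s⁻¹)
    nucleophile + acid set free ⇌ protonated nucleophile, settled at all times (K = 8.40 × 10⁵ M⁻¹)
    acid set free + free base ⇌ salt of the base (K = 2.20 × 10⁶ M⁻¹, k = 0.160 M⁻¹ s⁻¹)
    2 free base → self-condensation product (k = 0.0210 M⁻¹ s⁻¹)
    electrophile + target → side product (k = 0.0130 M⁻¹ s⁻¹)

The flasks give 9.59% for ash, 9.08% for maple and 8.53% for larch, a change of 1.1 points, so the answer is no change. In ash, s · t stands 1.4 points above the result. There the half-life of electrophile by its step with nucleophile is 21 h at 0.127 h and 60 h at 3.00 h.

Ash read at 80 min has t / t_last = 0.889, inside the readings, and s gives: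

    s · t = 4.89%

The computed result for that flask is 4.89%.

Readings and results were generated by integration with made-up constants; noise was put on by code.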